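Ring C is cut at C3–C4 and O1–C8a. This gives a ring A acyl-anion equivalent (a 2-aryl-1,3-dithiane with fluorine on C8a) and an enantiopure ring B styrene oxide that already holds O1, C2 and C3. In one flask the lithiated dithiane opens the epoxide at C3 and the released C2 alkoxide displaces fluoride at C8a, a (3+3) annulation that carries C2 in unchanged. It exploits the meta relation of the ring A oxygens: the C5 and C7 methoxy groups are meta to C8a, so they do not hinder SNAr. The same fluorine first directs lithiation to C8 (prenyl) and C4a (formyl). C4 is set afterwards by reduction and Mitsunobu inversion.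

Key step: step 5

Remark: the target is the (2S,4R) isomer, which is the 2,4-trans flavan-4-ol (2-aryl pseudo-equatorial, 4-OH pseudo-axial); flavonoid numbering is used for all chroman compounds, prenyl stands for 3-methylbut-2-en-1-yl, and 1, 2 and 6 are taken as commercial.

Step 1
Reactants: 1 1-fluoro-3,5-dimethoxybenzene; 2 prenyl bromide (1-bromo-3-methylbut-2-ene)
Product: 3 1-fluoro-3,5-dimethoxy-2-prenylbenzene
Conditions: LiN(i-Pr)2 (LDA), THF, −78 °C; CuBr·SMe2 (10 mol %), 2, −78 °C, then slowly to −20 °C
Reagents that add atoms: none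
Why: Directed ortho-metalation, in which the amide base removes only the proton flanked by F and OMe (the two such sites are equivalent by symmetry, and the site between the two methoxy groups is not acidic enough for LDA), followed by copper-catalysed allylic substitution at the primary carbon of 2.

Step 2
Reactants: 3 1-fluoro-3,5-dimethoxy-2-prenylbenzene
Product: 4 2-fluoro-4,6-dimethoxy-3-prenylbenzaldehyde
Conditions: LiN(i-Pr)2, THF, −78 °C; DMF, −78 → 0 °C; H2O
Reagents that add atoms: N,N-dimethylformamide CN(C)C=O
Why: A second directed ortho-metalation at the only remaining position next to fluorine (again flanked by OMe), followed by formylation of the aryllithium with DMF, puts the future C4 on C4a.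

Step 3
Reactants: 4 2-fluoro-4,6-dimethoxy-3-prenylbenzaldehyde
Product: 5 2-(2-fluoro-4,6-dimethoxy-3-prenylphenyl)-1,3-dithiane
Conditions: HS(CH2)3SH, BF3·OEt2 (20 mol %), CH2Cl2, −20 → 0 °C
Reagents that add atoms: propane-1,3-dithiol SCCCS
Why: Lewis acid-catalysed dithioacetalisation runs through a thionium ion that ring A stabilises well, and the catalytic acid and low temperature should spare the trisubstituted alkene.

Step 4
Reactants: 6 2-bromo-1-[4-(benzyloxy)phenyl]ethan-1-one
Product: 8 (R)-2-[4-(benzyloxy)phenyl]oxirane, via bromohydrin 7 (not isolated)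
Conditions: (R)-2-methyl-CBS-oxazaborolidine (10 mol %), BH3·SMe2, THF, 0 °C; MeOH; then K2CO3, MeOH, rt
Reagents that add atoms: none
Why: In this CBS reduction the (R)-oxazaborolidine treats the aryl group as the large substituent and should deliver hydride to the face that gives the (R)-bromohydrin, and the 3-exo-tet Williamson closure that follows leaves the carbinol C–O bond and its configuration untouched.

Step 5
Reactants: 5 2-(2-fluoro-4,6-dimethoxy-3-prenylphenyl)-1,3-dithiane; 8 (R)-2-[4-(benzyloxy)phenyl]oxirane
Product: 11 (2S)-2-[4-(benzyloxy)phenyl]-5,7-dimethoxy-8-prenylspiro[chromane-4,2'-[1,3]dithiane], via lithiated dithiane 9 (not isolated), via lithium alkoxide 10 (not isolated)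
Conditions: n-BuLi, THF, −30 °C; 8, −30 °C → rt; then KOt-Bu, DMPU, 65 °C
Reagents that add atoms: none
Why: n-BuLi removes the C2–H of the dithiane (Corey–Seebach umpolung, so the future C4 acts as an acyl anion), and carbanion 9 opens epoxide 8 by SN2 attack at its unsubstituted CH2, which makes C3–C4 and releases alkoxide 10. After exchange to potassium and warming, this alkoxide adds to the fluorine-bearing carbon C8a and expels fluoride (addition–elimination SNAr), which makes O1–C8a and closes ring C. Both halves are known reaction types, namely the opening of styrene oxides by 2-aryl-2-lithio-1,3-dithianes and the alkoxide cyclisation of 3-(2-fluoroaryl)propanols to chromans, and they are merely run in one flask here. The closure is a six-membered, formally 6-exo-trig attack, helped by the gem-disubstituent effect of the dithiane carbon and by both methoxy groups being meta to C8a, so that they do not oppose the Meisenheimer charge on C8, C6 and C4a. No stereocentre is created, because C2 comes from the epoxide and its C–O bond is never broken, so (R)-8 should give (2S)-11 with retention (the descriptor changes only through the priority rules). The step needs terminal rather than benzylic epoxide opening, secured by the bulk of 9 and the absence of Lewis acid, and displacement of fluoride rather than of the C5 methoxy group, secured by the far better leaving ability of fluoride in SNAr; since C8 is blocked no aryne can form, and since C4 is masked neither elimination nor retro-oxa-Michael racemisation is possible.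

Step 6
Reactants: 11 (2S)-2-[4-(benzyloxy)phenyl]-5,7-dimethoxy-8-prenylspiro[chromane-4,2'-[1,3]dithiane]
Product: 12 (2S)-4'-benzyloxy-5,7-dimethoxy-8-prenylflavanone
Conditions: MeI, CaCO3, MeCN–H2O (9:1), 45 °C
Reagents that add atoms: water O
Why: Alkylative dithiane hydrolysis (S-methylation, opening to a thionium ion stabilised by ring A, capture by water) runs in a buffered, almost neutral medium that should leave the alkene, the benzyl ether and the base-sensitive C2 untouched.

Step 7
Reactants: 12 (2S)-4'-benzyloxy-5,7-dimethoxy-8-prenylflavanone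
Product: 13 (2S)-5,4'-dihydroxy-7-methoxy-8-prenylflavanone
Conditions: BCl3, C6HMe5, CH2Cl2, −78 → 0 °C; H2O
Reagents that add atoms: none
Why: In this Lewis acid ether cleavage BCl3 chelates between the C4 carbonyl and the C5 methoxy group, so only this methyl ether falls while the C7 methoxy group stays, and the benzyl ether is cleaved by the same reagent with pentamethylbenzene as a non-basic scavenger of the benzyl cation.

Step 8
Reactants: 13 (2S)-5,4'-dihydroxy-7-methoxy-8-prenylflavanone
Product: 14 (2S)-5,4'-bis(tert-butyldimethylsilyloxy)-7-methoxy-8-prenylflavanone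
Conditions: TBSOTf, 2,6-lutidine, CH2Cl2, 0 °C
Reagents that add atoms: tert-butyldimethylsilyl triflate CC(C)(C)[Si](C)(C)OS(=O)(=O)C(F)(F)F
Why: In this O-silylation the reactive silyl triflate should also cap the hydrogen-bonded C5 phenol, while the hindered weak base should neither enolise the ketone nor open ring C.

Step 9
Reactants: 14 (2S)-5,4'-bis(tert-butyldimethylsilyloxy)-7-methoxy-8-prenylflavanone
Product: 15 (2S,4S)-5,4'-bis(tert-butyldimethylsilyloxy)-7-methoxy-8-prenylflavan-4-ol (2,4-cis)
Conditions: NaBH4, THF–MeOH (4:1), 0 °C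
Reagents that add atoms: none
Why: In this substrate-controlled hydride reduction the small hydride attacks C4 of the half-chair (2-aryl pseudo-equatorial) along the pseudo-axial trajectory, which should give the pseudo-equatorial alcohol, that is the 2,4-cis (4S) isomer needed for the inversion.

Step 10
Reactants: 15 (2S,4S)-5,4'-bis(tert-butyldimethylsilyloxy)-7-methoxy-8-prenylflavan-4-ol
Product: 17 (2S,4R)-5,4'-bis(tert-butyldimethylsilyloxy)-7-methoxy-8-prenylflavan-4-ol (2,4-trans), via trans chloroacetate 16 (not isolated)
Conditions: ClCH2CO2H, PPh3, DIAD, toluene–THF, −20 → 0 °C; then NH3 (7 M in MeOH), 0 °C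
Reagents that add atoms: chloroacetic acid OC(=O)CCl
Why: In this Mitsunobu reaction chloroacetate displaces the C4 oxyphosphonium group from the opposite face and so inverts C4 from S to R (should the electron-rich benzylic centre ionise instead, pseudo-axial capture of the cation leads to the same 2,4-trans ester), and ammonolysis then cleaves the acyl–oxygen bond without touching C4.

Step 11
Reactants: 17 (2S,4R)-5,4'-bis(tert-butyldimethylsilyloxy)-7-methoxy-8-prenylflavan-4-ol
Product: 18 (2S,4R)-4,5,4'-trihydroxy-7-methoxy-8-prenylflavan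
Conditions: n-Bu4NF, AcOH, THF, 0 °C
Reagents that add atoms: none
Why: Fluoride removes both aryl silyl ethers, and the acetic acid buffer keeps the C5 phenol protonated, which should suppress loss of the C4 hydroxyl through an ortho-quinone methide, so C2 and C4 stay as set.

Compound list
1 | 1-fluoro-3,5-dimethoxybenzene | COc1cc(F)cc(OC)c1 | starting material
2 | prenyl bromide (1-bromo-3-methylbut-2-ene) | CC(C)=CCBr | starting material
3 | 1-fluoro-3,5-dimethoxy-2-prenylbenzene | COc1cc(F)c(CC=C(C)C)c(OC)c1 | intermediate
4 | 2-fluoro-4,6-dimethoxy-3-prenylbenzaldehyde | COc1cc(OC)c(CC=C(C)C)c(F)c1C=O | intermediate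
5 | 2-(2-fluoro-4,6-dimethoxy-3-prenylphenyl)-1,3-dithiane | COc1cc(OC)c(CC=C(C)C)c(F)c1C1SCCCS1 | intermediate
6 | 2-bromo-1-[4-(benzyloxy)phenyl]ethan-1-one | O=C(CBr)c1ccc(OCc2ccccc2)cc1 | starting material
7 | (R)-2-bromo-1-[4-(benzyloxy)phenyl]ethan-1-ol (not isolated) | O[C@H](c1ccc(OCc2ccccc2)cc1)CBr | intermediate
8 | (R)-2-[4-(benzyloxy)phenyl]oxirane | O1[C@H](c2ccc(OCc3ccccc3)cc2)C1 | intermediate
9 | 2-lithio-2-(2-fluoro-4,6-dimethoxy-3-prenylphenyl)-1,3-dithiane (not isolated) | [Li]C1(SCCCS1)c1c(F)c(CC=C(C)C)c(OC)cc1OC | intermediate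
10 | lithium (S)-1-[4-(benzyloxy)phenyl]-2-[2-(2-fluoro-4,6-dimethoxy-3-prenylphenyl)-1,3-dithian-2-yl]ethan-1-olate (not isolated) | [Li]O[C@H](c1ccc(OCc2ccccc2)cc1)CC1(SCCCS1)c1c(F)c(CC=C(C)C)c(OC)cc1OC | intermediate
11 | (2S)-2-[4-(benzyloxy)phenyl]-5,7-dimethoxy-8-prenylspiro[chromane-4,2'-[1,3]dithiane] | COc1cc(OC)c2c(c1CC=C(C)C)O[C@H](c1ccc(OCc3ccccc3)cc1)CC21SCCCS1 | intermediate
12 | (2S)-4'-benzyloxy-5,7-dimethoxy-8-prenylflavanone | COc1cc(OC)c2c(c1CC=C(C)C)O[C@H](c1ccc(OCc3ccccc3)cc1)CC2=O | intermediate
13 | (2S)-5,4'-dihydroxy-7-methoxy-8-prenylflavanone | COc1cc(O)c2c(c1CC=C(C)C)O[C@H](c1ccc(O)cc1)CC2=O | intermediate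
14 | (2S)-5,4'-bis(tert-butyldimethylsilyloxy)-7-methoxy-8-prenylflavanone | COc1cc(O[Si](C)(C)C(C)(C)C)c2c(c1CC=C(C)C)O[C@H](c1ccc(O[Si](C)(C)C(C)(C)C)cc1)CC2=O | intermediate
15 | (2S,4S)-5,4'-bis(tert-butyldimethylsilyloxy)-7-methoxy-8-prenylflavan-4-ol (2,4-cis) | COc1cc(O[Si](C)(C)C(C)(C)C)c2c(c1CC=C(C)C)O[C@H](c1ccc(O[Si](C)(C)C(C)(C)C)cc1)C[C@@H]2O | intermediate
16 | (2S,4R)-5,4'-bis(tert-butyldimethylsilyloxy)-7-methoxy-8-prenylflavan-4-yl chloroacetate (2,4-trans, not isolated) | COc1cc(O[Si](C)(C)C(C)(C)C)c2c(c1CC=C(C)C)O[C@H](c1ccc(O[Si](C)(C)C(C)(C)C)cc1)C[C@H]2OC(=O)CCl | intermediate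
17 | (2S,4R)-5,4'-bis(tert-butyldimethylsilyloxy)-7-methoxy-8-prenylflavan-4-ol (2,4-trans) | COc1cc(O[Si](C)(C)C(C)(C)C)c2c(c1CC=C(C)C)O[C@H](c1ccc(O[Si](C)(C)C(C)(C)C)cc1)C[C@H]2O | intermediate
18 | (2S,4R)-4,5,4'-trihydroxy-7-methoxy-8-prenylflavan | COc1cc(O)c2c(c1CC=C(C)C)O[C@H](c1ccc(O)cc1)C[C@H]2O | target

Total step count: 11
Longest linear sequence: 10 steps (1 → 3 → 4 → 5 → 11 → 12 → 13 → 14 → 15 → 17 → 18); step 4 is the one-step side branch.

Steps most likely to fail

Step 5. Metalation of the doubly ortho-substituted dithiane may be incomplete. Fluoride displacement on a ring without an electron-withdrawing group may also be slow enough for the hot alkoxide medium to move the prenyl double bond into conjugation.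
- The fallback sets out from 5 and 8 and comes back at 12; it makes the two bonds in separate flasks.
- Only the epoxide opening is run (n-BuLi, THF, −30 °C → rt, aqueous quench), and (S)-1-[4-(benzyloxy)phenyl]-2-[2-(2-fluoro-4,6-dimethoxy-3-prenylphenyl)-1,3-dithian-2-yl]ethan-1-ol F1 is isolated.
- MeI and CaCO3 in aqueous MeCN then unmask (S)-3-[4-(benzyloxy)phenyl]-1-(2-fluoro-4,6-dimethoxy-3-prenylphenyl)-3-hydroxypropan-1-one F2.
- In F2 the fluorine stands ortho to an aryl ketone, so the closure becomes a carbonyl-activated SNAr. It should run with Cs2CO3 in MeCN at room temperature with short contact and give 12 directly.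

Step 10. The activated, very electron-rich benzylic centre may ionise and then lose a C3 proton (elimination towards the flav-3-ene), or the cation may be captured without facial selectivity.

Step 7. During the slower methyl ether cleavage the carbonyl-bound Lewis acid may assist opening of the C2–O1 bond, which erodes C2 through the chalcone. The hydrogen chloride formed may also add to the prenyl alkene.
- The fallback sets out from 12 and comes back at 13; it splits the two cleavages by mechanism.
- MgI2·OEt2 in THF at 60 °C removes only the chelated C5 methyl group by iodide SN2 attack and should give (2S)-4'-benzyloxy-5-hydroxy-7-methoxy-8-prenylflavanone F3.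
- The benzyl ether is then removed with BCl3 and C6HMe5 in CH2Cl2 at −78 °C in a short contact, without any warming.

Further compounds
F1 | step 5 | (S)-1-[4-(benzyloxy)phenyl]-2-[2-(2-fluoro-4,6-dimethoxy-3-prenylphenyl)-1,3-dithian-2-yl]ethan-1-ol | O[C@H](c1ccc(OCc2ccccc2)cc1)CC1(SCCCS1)c1c(F)c(CC=C(C)C)c(OC)cc1OC
F2 | step 5 | (S)-3-[4-(benzyloxy)phenyl]-1-(2-fluoro-4,6-dimethoxy-3-prenylphenyl)-3-hydroxypropan-1-one | O[C@H](c1ccc(OCc2ccccc2)cc1)CC(=O)c1c(F)c(CC=C(C)C)c(OC)cc1OC
F3 | step 7 | (2S)-4'-benzyloxy-5-hydroxy-7-methoxy-8-prenylflavanone | COc1cc(O)c2c(c1CC=C(C)C)O[C@H](c1ccc(OCc3ccccc3)cc1)CC2=O
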